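**Plan** (chain numbering: C1 = CH3 on the CHCl carbon … C13 = CH2 on furan ring A; ring A = O1, C2 carrying the CH2 to 3-furyl ring B, C3–H, C4 carrying C13, C5–H)
Cuts, in retrosynthetic order: C2–Cl (chloride opening of a cis-2,3-epoxy ketone), the oxirane oxygen (back to a (Z)-enone), C3–C4 (propenyl addition to a C4 aldehyde), ring A at C3=C4 and at its O1 acetal linkage, C13–C4 of ring A (B-alkyl Suzuki coupling) and C11–C12 (allyl–vinyl coupling).
Enabling feature: the 2,4-disubstituted furan ring A maps atom for atom onto a mixed acetal of a 2-alkylacrolein (acetal carbon = C5, α-carbon = C4) and a vinyl carbinol (carbinol carbon = C2, vinyl CH = C3). Metathesis therefore closes C3=C4, and loss of the acetal alkoxy group aromatises, with no substitution on a preformed furan.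
Forward: (R)-citronellol is silylated and extended at its E-methyl group to the 2-alkylacrolein diethyl acetal; furan-3-carbaldehyde gives 1-(furan-3-yl)but-3-en-2-ol; acetal exchange joins them, ring A is closed, and C1–C3 are then added at the other chain end.
Stereochemistry: C6 comes from (R)-citronellol, the E C9=C10 alkene from SeO2 oxidation of the E-methyl group, and C2/C3 from ligand-controlled cis-epoxidation of the (Z)-enone followed by SN2 opening at C2 with inversion.

Key step: step 10

Assumption: the catalyst formed from Yb(O-i-Pr)3 and 3-(hydroxymethyl)-1,1'-bi-2-naphthol is taken to attack the same enone face in the Z series as lanthanoid–binaphthoxide catalysts do in the E series, so the (S)-ligand is assigned to the (2R,3R)-cis-epoxide.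

**Step 1**
Reactants: 1 (R)-citronellol
Product: 2 tert-butyl{[(3R)-3,7-dimethyloct-6-en-1-yl]oxy}diphenylsilane
Conditions: TBDPSCl, imidazole, CH2Cl2, 0 °C → rt
Reagents that add atoms: tert-butyl(chloro)diphenylsilane, CC(C)(C)[Si](Cl)(c1ccccc1)c1ccccc1
Why: Imidazole-promoted silylation of the primary alcohol; the TBDPS ether is chosen because it should survive SeO2, organomagnesium and organoboron reagents, aqueous base, PPTS and the metathesis catalyst and is removed by fluoride alone.

**Step 2**
Reactants: 2 tert-butyl{[(3R)-3,7-dimethyloct-6-en-1-yl]oxy}diphenylsilane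
Product: 3 (2E,6R)-8-[(tert-butyldiphenylsilyl)oxy]-2,6-dimethyloct-2-en-1-ol
Conditions: SeO2 (cat.), t-BuOOH, salicylic acid (cat.), CH2Cl2, rt
Reagents that add atoms: tert-butyl hydroperoxide, CC(C)(C)OO
Why: Riley-type allylic oxidation, in which the ene reaction of SeO2 at the trisubstituted alkene and a [2,3]-sigmatropic shift hydroxylate the methyl group trans to the chain, fixing the E geometry of the later C9=C10 bond.

**Step 3**
Reactants: 3 (2E,6R)-8-[(tert-butyldiphenylsilyl)oxy]-2,6-dimethyloct-2-en-1-ol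
Product: 4 {[(3R,6E)-8-bromo-3,7-dimethyloct-6-en-1-yl]oxy}(tert-butyl)diphenylsilane
Conditions: CBr4, PPh3, CH2Cl2, 0 °C
Reagents that add atoms: tetrabromomethane, BrC(Br)(Br)Br
Why: Appel bromination by SN2 displacement of the oxyphosphonium group at the primary allylic carbon under neutral conditions, so alkene geometry and silyl ether are kept.

**Step 4**
Reactants: 4 {[(3R,6E)-8-bromo-3,7-dimethyloct-6-en-1-yl]oxy}(tert-butyl)diphenylsilane
Product: 5 tert-butyl{[(3R,6E)-3,7-dimethyldeca-6,9-dien-1-yl]oxy}diphenylsilane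
Conditions: CH2=CHMgBr, CuI (cat.), THF, −30 → 0 °C
Reagents that add atoms: vinylmagnesium bromide, C=C[Mg]Br
Why: Copper-catalysed cross-coupling of a primary allylic bromide with a vinyl Grignard reagent, which should occur at the unhindered CH2 terminus (SN2, not SN2') with retention of the E alkene and forms C11–C12 as a skipped diene.

**Step 5**
Reactants: 5 tert-butyl{[(3R,6E)-3,7-dimethyldeca-6,9-dien-1-yl]oxy}diphenylsilane; 6 2-bromo-3,3-diethoxyprop-1-ene
Product: 8 tert-butyl{[(3R,6E)-11-(diethoxymethyl)-3,7-dimethyldodeca-6,11-dien-1-yl]oxy}diphenylsilane, via B-alkyl-9-BBN 7 (not isolated)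
Conditions: 9-BBN, THF, 0 °C → rt; then 6, PdCl2(dppf) (cat.), AsPh3, Cs2CO3, DMF/H2O, rt
Reagents that add atoms: none
Why: Hydroboration followed by B-alkyl Suzuki–Miyaura coupling, in which 9-BBN adds anti-Markovnikov to the monosubstituted alkene only and the borane transfers its primary alkyl group under aqueous base to the alkenylpalladium bromide formed from 6 and zerovalent palladium, joining C13 to the future ring A carbon 4 while acetal, silyl ether and trisubstituted alkene are left alone.

**Step 6**
Reactants: 9 furan-3-carbaldehyde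
Product: 10 3-(2-methoxyethenyl)furan (E/Z mixture)
Conditions: Ph3P(CH2OMe)Cl, KOt-Bu, THF, 0 °C
Reagents that add atoms: (methoxymethyl)triphenylphosphonium chloride, COC[P+](c1ccccc1)(c1ccccc1)c1ccccc1.[Cl-]
Why: Wittig methoxymethylenation of the aldehyde, a one-carbon homologation for which the enol ether geometry is of no consequence.

**Step 7**
Reactants: 10 3-(2-methoxyethenyl)furan
Product: 11 2-(furan-3-yl)acetaldehyde
Conditions: 1 M aq. HCl, THF, 0 °C → rt, short reaction time; used crude
Reagents that add atoms: water, O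
Why: Acid-catalysed enol ether hydrolysis by way of the oxocarbenium ion and hemiacetal unmasks the homologous aldehyde, which is used at once because arylacetaldehydes enolise and self-condense.

**Step 8**
Reactants: 11 2-(furan-3-yl)acetaldehyde
Product: 12 1-(furan-3-yl)but-3-en-2-ol (racemic)
Conditions: CH2=CHMgBr, THF, −78 °C; H2O
Reagents that add atoms: vinylmagnesium bromide, C=C[Mg]Br
Why: 1,2-Addition of the vinyl Grignard reagent to the aldehyde at low temperature, where addition should outrun enolisation; the carbinol is racemic by design because this centre becomes sp2 in ring A.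

**Step 9**
Reactants: 8 tert-butyl{[(3R,6E)-11-(diethoxymethyl)-3,7-dimethyldodeca-6,11-dien-1-yl]oxy}diphenylsilane; 12 1-(furan-3-yl)but-3-en-2-ol
Product: 13 tert-butyl{[(3R,6E)-11-{ethoxy[(1-(furan-3-yl)but-3-en-2-yl)oxy]methyl}-3,7-dimethyldodeca-6,11-dien-1-yl]oxy}diphenylsilane (mixture at the acetal and carbinol carbons)
Conditions: PPTS (cat.), toluene, 45 °C, reduced pressure (EtOH removed); 12 limiting, excess 8 recovered
Reagents that add atoms: none
Why: Acid-catalysed transacetalisation through the 2-alkylallyl oxocarbenium ion, pulled towards the mixed acetal by removal of ethanol, with 12 kept limiting so that a second exchange (whose product would offer a seven-ring closure in step 10) stays minor.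

**Step 10**
Reactants: 13 tert-butyl{[(3R,6E)-11-{ethoxy[(1-(furan-3-yl)but-3-en-2-yl)oxy]methyl}-3,7-dimethyldodeca-6,11-dien-1-yl]oxy}diphenylsilane
Product: 15 tert-butyl{[(3R,6E)-10-[5-(furan-3-ylmethyl)furan-3-yl]-3,7-dimethyldec-6-en-1-yl]oxy}diphenylsilane, via 2-ethoxy-2,5-dihydrofuran 14 (not isolated)
Conditions: second-generation Grubbs catalyst (H2IMes)(PCy3)Cl2Ru=CHPh (5 mol%), CH2Cl2 (5 mM), 40 °C; then PPTS (cat.), same flask, 40 °C
Reagents that add atoms: none
Why: Ring-closing olefin metathesis followed by eliminative aromatisation, the known route from allylic mixed acetals of acroleins to furans: the Ru=CHPh unit exchanges with the monosubstituted vinyl group of the allylic ether, the new alkylidene adds across the 1,1-disubstituted alkene through a four-membered metallacycle, and cycloreversion releases ethene and dihydrofuran 14. Ring A is thereby closed as a five-membered ring at its C3=C4 bond, with O1, C2 and C5 already in place from the acetal. PPTS then ionises the cyclic acetal at C5 and the oxocarbenium ion loses the C2 proton, so the gain in aromaticity makes the sequence irreversible and the 2,4-pattern follows from connectivity alone. No stereocentre is created, since the acetal and carbinol centres of 13 both become sp2. The selectivity needed is chemoselectivity: the catalyst loads at the only monosubstituted alkene, five-ring closure should outrun any reaction at the trisubstituted C9=C10 alkene (which would need a nine-membered ring or a tetrasubstituted cyclopentene), and ring B is aromatic and inert. High dilution and the use of the mixed acetal rather than a doubly exchanged one suppress dimerisation and seven-ring closure.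

**Step 11**
Reactants: 15 tert-butyl{[(3R,6E)-10-[5-(furan-3-ylmethyl)furan-3-yl]-3,7-dimethyldec-6-en-1-yl]oxy}diphenylsilane
Product: 16 (3R,6E)-10-[5-(furan-3-ylmethyl)furan-3-yl]-3,7-dimethyldec-6-en-1-ol
Conditions: TBAF, THF, rt
Reagents that add atoms: none
Why: Fluoride-induced cleavage of the Si–O bond, driven by the strong Si–F bond, which leaves furans and alkenes untouched.

**Step 12**
Reactants: 16 (3R,6E)-10-[5-(furan-3-ylmethyl)furan-3-yl]-3,7-dimethyldec-6-en-1-ol
Product: 17 (3R,6E)-10-[5-(furan-3-ylmethyl)furan-3-yl]-3,7-dimethyldec-6-enal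
Conditions: Dess–Martin periodinane, NaHCO3, CH2Cl2, 0 °C → rt
Reagents that add atoms: none
Why: Dess–Martin oxidation of the primary alcohol under buffered conditions that spare the acid-sensitive furans, with C6 lying β to the new carbonyl and therefore not epimerisable.

**Step 13**
Reactants: 17 (3R,6E)-10-[5-(furan-3-ylmethyl)furan-3-yl]-3,7-dimethyldec-6-enal
Product: 18 (2Z,6R,9E)-13-[5-(furan-3-ylmethyl)furan-3-yl]-6,10-dimethyltrideca-2,9-dien-4-ol (both C4 epimers)
Conditions: (Z)-1-bromoprop-1-ene, t-BuLi (2 equiv per bromide), Et2O, −78 °C; then 17, −78 °C; H2O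
Reagents that add atoms: (Z)-1-bromoprop-1-ene, C/C=C\Br (used as (Z)-prop-1-enyllithium, C/C=C\[Li])
Why: Bromine–lithium exchange with retention at the sp2 carbon followed by 1,2-addition of the alkenyllithium to the aldehyde forms C3–C4 with the Z alkene intact; the C4 carbinol centre is formed unselectively and is removed in step 14.

**Step 14**
Reactants: 18 (2Z,6R,9E)-13-[5-(furan-3-ylmethyl)furan-3-yl]-6,10-dimethyltrideca-2,9-dien-4-ol
Product: 19 (2Z,6R,9E)-13-[5-(furan-3-ylmethyl)furan-3-yl]-6,10-dimethyltrideca-2,9-dien-4-one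
Conditions: Dess–Martin periodinane, NaHCO3, CH2Cl2, 0 °C, light excluded; used promptly
Reagents that add atoms: none
Why: Dess–Martin oxidation of the allylic alcohol under buffered conditions, chosen to avoid acid-, base- or radical-mediated Z to E isomerisation of the cis-enone.

**Step 15**
Reactants: 19 (2Z,6R,9E)-13-[5-(furan-3-ylmethyl)furan-3-yl]-6,10-dimethyltrideca-2,9-dien-4-one
Product: 20 (3R,6E)-10-[5-(furan-3-ylmethyl)furan-3-yl]-3,7-dimethyl-1-[(2R,3R)-3-methyloxiran-2-yl]dec-6-en-1-one (cis-epoxide)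
Conditions: Yb(O-i-Pr)3 (10 mol%), (S)-3-(hydroxymethyl)-1,1'-bi-2-naphthol (10 mol%), t-BuOOH (decane), 4 Å MS, THF, rt
Reagents that add atoms: tert-butyl hydroperoxide, CC(C)(C)OO
Why: Catalytic asymmetric nucleophilic (Weitz–Scheffer-type) epoxidation of a cis-enone, in which peroxide bound to the catalyst formed from Yb(O-i-Pr)3 and the ligand adds to one face of C2 of the s-cis enone and the peroxy-enolate closes before C2–C3 rotation, so the cis relationship is kept and the ligand should set C2 and C3 both as R, C6 being too remote to interfere.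

**Step 16**
Reactants: 20 (3R,6E)-10-[5-(furan-3-ylmethyl)furan-3-yl]-3,7-dimethyl-1-[(2R,3R)-3-methyloxiran-2-yl]dec-6-en-1-one
Product: 21 (2S,3S,6R,9E)-2-chloro-13-[5-(furan-3-ylmethyl)furan-3-yl]-3-hydroxy-6,10-dimethyltridec-9-en-4-one
Conditions: anhydrous MgCl2, THF, 0 °C → rt; H2O
Reagents that add atoms: magnesium chloride, [Mg+2].[Cl-].[Cl-]
Why: Chelation-assisted SN2 opening of an α,β-epoxy ketone, in which MgCl2 bridges the ketone and oxirane oxygens and chloride attacks C2 (the carbon remote from the electron-withdrawing carbonyl) with inversion to give 2S, while the untouched C3–O bond becomes the 3S hydroxyl of the threo chlorohydrin.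

**Compound list**
1 | (R)-citronellol, (3R)-3,7-dimethyloct-6-en-1-ol | CC(C)=CCC[C@@H](C)CCO | starting material
2 | tert-butyl{[(3R)-3,7-dimethyloct-6-en-1-yl]oxy}diphenylsilane | CC(C)=CCC[C@@H](C)CCO[Si](c1ccccc1)(c1ccccc1)C(C)(C)C | intermediate
3 | (2E,6R)-8-[(tert-butyldiphenylsilyl)oxy]-2,6-dimethyloct-2-en-1-ol | OC/C(C)=C/CC[C@@H](C)CCO[Si](c1ccccc1)(c1ccccc1)C(C)(C)C | intermediate
4 | {[(3R,6E)-8-bromo-3,7-dimethyloct-6-en-1-yl]oxy}(tert-butyl)diphenylsilane | BrC/C(C)=C/CC[C@@H](C)CCO[Si](c1ccccc1)(c1ccccc1)C(C)(C)C | intermediate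
5 | tert-butyl{[(3R,6E)-3,7-dimethyldeca-6,9-dien-1-yl]oxy}diphenylsilane | C=CC/C(C)=C/CC[C@@H](C)CCO[Si](c1ccccc1)(c1ccccc1)C(C)(C)C | intermediate
6 | 2-bromo-3,3-diethoxyprop-1-ene (2-bromoacrolein diethyl acetal) | C=C(Br)C(OCC)OCC | starting material
7 | 9-{(4E,8R)-10-[(tert-butyldiphenylsilyl)oxy]-4,8-dimethyldec-4-en-1-yl}-9-borabicyclo[3.3.1]nonane | B1(CCC/C(C)=C/CC[C@@H](C)CCO[Si](c3ccccc3)(c3ccccc3)C(C)(C)C)C2CCCC1CCC2 | intermediate (not isolated)
8 | tert-butyl{[(3R,6E)-11-(diethoxymethyl)-3,7-dimethyldodeca-6,11-dien-1-yl]oxy}diphenylsilane | CCOC(OCC)C(=C)CCC/C(C)=C/CC[C@@H](C)CCO[Si](c1ccccc1)(c1ccccc1)C(C)(C)C | intermediate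
9 | furan-3-carbaldehyde | O=Cc1ccoc1 | starting material
10 | 3-(2-methoxyethenyl)furan (E/Z mixture) | COC=Cc1ccoc1 | intermediate
11 | 2-(furan-3-yl)acetaldehyde | O=CCc1ccoc1 | intermediate
12 | 1-(furan-3-yl)but-3-en-2-ol (racemic) | C=CC(O)Cc1ccoc1 | intermediate
13 | tert-butyl{[(3R,6E)-11-{ethoxy[(1-(furan-3-yl)but-3-en-2-yl)oxy]methyl}-3,7-dimethyldodeca-6,11-dien-1-yl]oxy}diphenylsilane (mixture at acetal and carbinol carbons) | C=CC(Cc1ccoc1)OC(OCC)C(=C)CCC/C(C)=C/CC[C@@H](C)CCO[Si](c1ccccc1)(c1ccccc1)C(C)(C)C | intermediate (key-step precursor)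
14 | tert-butyl{[(3R,6E)-10-[2-ethoxy-5-(furan-3-ylmethyl)-2,5-dihydrofuran-3-yl]-3,7-dimethyldec-6-en-1-yl]oxy}diphenylsilane (mixture at ring carbons 2 and 5) | CCOC1OC(Cc2ccoc2)C=C1CCC/C(C)=C/CC[C@@H](C)CCO[Si](c1ccccc1)(c1ccccc1)C(C)(C)C | intermediate (not isolated)
15 | tert-butyl{[(3R,6E)-10-[5-(furan-3-ylmethyl)furan-3-yl]-3,7-dimethyldec-6-en-1-yl]oxy}diphenylsilane | C/C(=C\CC[C@@H](C)CCO[Si](c1ccccc1)(c1ccccc1)C(C)(C)C)CCCc1coc(Cc2ccoc2)c1 | intermediate (key-step product)
16 | (3R,6E)-10-[5-(furan-3-ylmethyl)furan-3-yl]-3,7-dimethyldec-6-en-1-ol | C/C(=C\CC[C@@H](C)CCO)CCCc1coc(Cc2ccoc2)c1 | intermediate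
17 | (3R,6E)-10-[5-(furan-3-ylmethyl)furan-3-yl]-3,7-dimethyldec-6-enal | C/C(=C\CC[C@@H](C)CC=O)CCCc1coc(Cc2ccoc2)c1 | intermediate
18 | (2Z,6R,9E)-13-[5-(furan-3-ylmethyl)furan-3-yl]-6,10-dimethyltrideca-2,9-dien-4-ol (both C4 epimers) | C/C(=C\CC[C@@H](C)CC(O)/C=C\C)CCCc1coc(Cc2ccoc2)c1 | intermediate
19 | (2Z,6R,9E)-13-[5-(furan-3-ylmethyl)furan-3-yl]-6,10-dimethyltrideca-2,9-dien-4-one | C/C(=C\CC[C@@H](C)CC(=O)/C=C\C)CCCc1coc(Cc2ccoc2)c1 | intermediate
20 | (3R,6E)-10-[5-(furan-3-ylmethyl)furan-3-yl]-3,7-dimethyl-1-[(2R,3R)-3-methyloxiran-2-yl]dec-6-en-1-one | C/C(=C\CC[C@@H](C)CC(=O)[C@@H]3O[C@@H]3C)CCCc1coc(Cc2ccoc2)c1 | intermediate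
21 | (2S,3S,6R,9E)-2-chloro-13-[5-(furan-3-ylmethyl)furan-3-yl]-3-hydroxy-6,10-dimethyltridec-9-en-4-one | C/C(=C\CC[C@@H](C)CC(=O)[C@H](O)[C@H](C)Cl)CCCc1coc(Cc2ccoc2)c1 | target

**Step count**
Total: 16 steps. Longest linear sequence: 13 steps (1 → 21 through steps 1–5 and 9–16); the furyl carbinol 12 is made in 3 steps (6–8) and enters at step 9.

**Steps most likely to fail**

Step 15. Enantioface control and retention of the cis geometry may fail: the peroxide may add to the wrong enone face (the sense of induction is extrapolated), the peroxy-enolate may rotate about C2–C3 before closing and give the trans-oxirane, or the basic catalyst may isomerise the (Z)-enone. The fallback sets out from 19 and returns at 20, and moves the stereocontrol to a reduction that is then relayed by a hydroxyl group. Corey–Bakshi–Shibata reduction of 19 ((S)-Me-CBS oxazaborolidine, catecholborane, toluene, −78 °C; the propenyl group acting as the larger substituent) should give (2Z,4R,6R,9E)-13-[5-(furan-3-ylmethyl)furan-3-yl]-6,10-dimethyltrideca-2,9-dien-4-ol F1. Hydroxyl-directed epoxidation of F1 (Ti(O-i-Pr)4, t-BuOOH, 4 Å MS, CH2Cl2, −20 °C) should take place on the alkene face set by the conformer in which C4–H eclipses the double bond (least A(1,3) strain with the cis-methyl), giving the threo epoxy alcohol (1R,3R,6E)-10-[5-(furan-3-ylmethyl)furan-3-yl]-3,7-dimethyl-1-[(2S,3R)-3-methyloxiran-2-yl]dec-6-en-1-ol F2. Buffered Dess–Martin oxidation of F2 removes the C4 centre and gives 20.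

Step 16. Regioselectivity of the ring opening and survival of the product may fail: chloride may attack C3 next to the carbonyl, or the chloromagnesium alkoxide (ROMgCl) of the product may lose HCl or re-close to the oxirane. The fallback sets out from 20 and returns at 21, and replaces chelation by a silyl-transfer opening that caps the oxygen as it is released. Me3SiCl with catalytic Bu4NCl in CH2Cl2 at −20 °C should open the silylated oxirane at the carbon remote from the carbonyl and give (2S,3S,6R,9E)-2-chloro-13-[5-(furan-3-ylmethyl)furan-3-yl]-6,10-dimethyl-3-[(trimethylsilyl)oxy]tridec-9-en-4-one F3, in which no alkoxide is available for elimination. HF·pyridine in THF at 0 °C then frees the hydroxyl group to give 21.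

Step 9. The exchange is an equilibrium, so incomplete conversion, a second exchange (leading to dioxepine formation in step 10) and conjugate addition of the alcohol to the unsaturated oxocarbenium ion may all erode the mixed acetal. The fallback sets out from 8 and returns at 13, and makes the substitution stepwise and irreversible. Et3SiOTf and 2,4,6-trimethylpyridine in CH2Cl2 at 0 °C should convert one ethoxy group of 8 into a pyridinium leaving group, giving 1-[(6E,10R)-12-[(tert-butyldiphenylsilyl)oxy]-1-ethoxy-6,10-dimethyl-2-methylidenedodec-6-en-1-yl]-2,4,6-trimethylpyridin-1-ium trifluoromethanesulfonate F4. Addition of one equivalent of 12 displaces the pyridine and gives 13.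

**Further compounds**
F1 | step 15 | (2Z,4R,6R,9E)-13-[5-(furan-3-ylmethyl)furan-3-yl]-6,10-dimethyltrideca-2,9-dien-4-ol | C/C(=C\CC[C@@H](C)C[C@@H](O)/C=C\C)CCCc1coc(Cc2ccoc2)c1
F2 | step 15 | (1R,3R,6E)-10-[5-(furan-3-ylmethyl)furan-3-yl]-3,7-dimethyl-1-[(2S,3R)-3-methyloxiran-2-yl]dec-6-en-1-ol | C/C(=C\CC[C@@H](C)C[C@@H](O)[C@@H]3O[C@@H]3C)CCCc1coc(Cc2ccoc2)c1
F3 | step 16 | (2S,3S,6R,9E)-2-chloro-13-[5-(furan-3-ylmethyl)furan-3-yl]-6,10-dimethyl-3-[(trimethylsilyl)oxy]tridec-9-en-4-one | C/C(=C\CC[C@@H](C)CC(=O)[C@H](O[Si](C)(C)C)[C@H](C)Cl)CCCc1coc(Cc2ccoc2)c1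
F4 | step 9 | 1-[(6E,10R)-12-[(tert-butyldiphenylsilyl)oxy]-1-ethoxy-6,10-dimethyl-2-methylidenedodec-6-en-1-yl]-2,4,6-trimethylpyridin-1-ium trifluoromethanesulfonate | CCOC(C(=C)CCC/C(C)=C/CC[C@@H](C)CCO[Si](c1ccccc1)(c1ccccc1)C(C)(C)C)[n+]1c(C)cc(C)cc1C.[O-]S(=O)(=O)C(F)(F)F
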